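The flavone is cut across ring C at O1–C8a, C4–C4a and O1–C2. Ring A carries O1 (on C8a) and the C4 carbonyl (on C4a) on neighbouring carbons, with the C5 oxygen next to C4a. This is the pattern left when an acyl–oxygen bond adds across a 3-alkoxyaryne. In one operation a 3,5-bis(methoxymethoxy)benzyne should insert into the C–O bond of a 2,3-dimethoxycinnamic acid, and the resulting ortho-acyl phenoxide should close ring C by displacing the β-methoxy group. The precursors are an ortho-silylaryl triflate made from phloroglucinol and a β-methoxyacrylic acid that already carries the 3-methoxy group and the prenylated ring B.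

Key step: step 9

Remark: the enol ether and the acid derived from it are drawn as Z isomers (β-methoxy trans to the carbonyl), the geometry expected from a dissociated enolate; the E isomers would serve equally, because the key step removes this methoxy group and makes the double bond part of ring C.

Step 1
Reactants: 1 phloroglucinol
Product: 2 3,5-bis(methoxymethoxy)phenol
Conditions: MOMCl (2.1 equiv), i-Pr2NEt, DMF–CH2Cl2, 0 °C → rt
Reagents that add atoms: chloromethyl methyl ether, COCCl
Why: Williamson-type O-alkylation of a phenol by an α-chloro ether; the three hydroxyls are equivalent, so two equivalents of MOMCl should give the bis-ether as the main component of a statistical mixture, from which the mono-ether (recyclable) and tris-ether are removed by chromatography.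

Step 2
Reactants: 2 3,5-bis(methoxymethoxy)phenol
Product: 3 2-bromo-3,5-bis(methoxymethoxy)phenol
Conditions: NBS (1.0 equiv), CH2Cl2, −78 °C → −20 °C
Reagents that add atoms: N-bromosuccinimide, O=C1CCC(=O)N1Br
Why: Electrophilic aromatic bromination; the two equivalent positions ortho to the free hydroxyl should be preferred over the position between the two MOM ethers on statistical and steric grounds and through hydrogen-bond delivery of NBS in a non-polar solvent, while one equivalent of NBS at low temperature limits a second bromination.

Step 3
Reactants: 3 2-bromo-3,5-bis(methoxymethoxy)phenol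
Product: 4 [2-bromo-3,5-bis(methoxymethoxy)phenoxy]trimethylsilane
Conditions: HMDS, THF, 65 °C; evaporate
Reagents that add atoms: hexamethyldisilazane, C[Si](C)(C)N[Si](C)(C)C
Why: O-Silylation of a phenol with a silazane, which releases only volatile ammonia, so the moisture-sensitive silyl ether can be used after simple evaporation.

Step 4
Reactants: 4 [2-bromo-3,5-bis(methoxymethoxy)phenoxy]trimethylsilane
Product: 7 3,5-bis(methoxymethoxy)-2-(trimethylsilyl)phenyl trifluoromethanesulfonate, via aryllithium 5 (not isolated), via lithium silylphenoxide 6 (not isolated)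
Conditions: n-BuLi, THF, −100 °C → −80 °C; then Tf2O, −100 °C → −80 °C
Reagents that add atoms: trifluoromethanesulfonic anhydride, O=S(=O)(OS(=O)(=O)C(F)(F)F)C(F)(F)F
Why: Bromine–lithium exchange followed by an anionic 1,3-shift of silicon from oxygen to carbon (retro-Brook rearrangement), driven by formation of the lithium phenoxide, which is then O-triflated at a temperature at which the MOM acetals should not react with the anhydride.

Step 5
Reactants: 8 methyl 4-hydroxybenzoate; 9 prenyl bromide (1-bromo-3-methylbut-2-ene)
Product: 10 methyl 4-(3-methylbut-2-enyloxy)benzoate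
Conditions: K2CO3, acetone, 56 °C
Reagents that add atoms: none
Why: Williamson ether synthesis, in which the phenoxide displaces bromide from the primary allylic halide in an SN2 reaction.

Step 6
Reactants: 10 methyl 4-(3-methylbut-2-enyloxy)benzoate; 11 methyl methoxyacetate
Product: 13 methyl 2-methoxy-3-oxo-3-[4-(3-methylbut-2-enyloxy)phenyl]propanoate, via lithium enolate 12 (not isolated)
Conditions: LiN(SiMe3)2 (2.6 equiv), 11 (1.5 equiv), THF, −78 °C; then 10, −78 °C → rt; aq. NH4Cl
Reagents that add atoms: none
Why: Crossed Claisen condensation of a preformed ester enolate with a non-enolisable ester, pulled forward by deprotonation of the β-keto ester by the surplus base; the product is racemic and its stereocentre disappears in step 7.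

Step 7
Reactants: 13 methyl 2-methoxy-3-oxo-3-[4-(3-methylbut-2-enyloxy)phenyl]propanoate
Product: 14 methyl (Z)-2,3-dimethoxy-3-[4-(3-methylbut-2-enyloxy)phenyl]prop-2-enoate
Conditions: Me2SO4, Cs2CO3, DMF, 0 °C → rt
Reagents that add atoms: dimethyl sulfate, COS(=O)(=O)OC
Why: O-Alkylation of an ambident β-keto ester enolate; a dissociated caesium enolate in DMF and the hard electrophile dimethyl sulfate favour attack through oxygen, and C-methylation would have to build a quaternary carbon beside a methoxy group, while the extended enolate should place the new methoxy group trans to the ester.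

Step 8
Reactants: 14 methyl (Z)-2,3-dimethoxy-3-[4-(3-methylbut-2-enyloxy)phenyl]prop-2-enoate
Product: 15 (Z)-2,3-dimethoxy-3-[4-(3-methylbut-2-enyloxy)phenyl]prop-2-enoic acid
Conditions: LiOH, THF–MeOH–H2O, 50 °C; then 1 M HCl to pH 3–4, 0 °C
Reagents that add atoms: lithium hydroxide, [Li+].[OH-]
Why: Ester saponification by acyl–oxygen cleavage; the tetrasubstituted, electron-rich β-carbon should resist conjugate attack by hydroxide, and brief cold acidification to pH 3–4 should free the acid without hydrolysing the enol ether.

Step 9
Reactants: 7 3,5-bis(methoxymethoxy)-2-(trimethylsilyl)phenyl trifluoromethanesulfonate; 15 (Z)-2,3-dimethoxy-3-[4-(3-methylbut-2-enyloxy)phenyl]prop-2-enoic acid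
Product: 18 3-methoxy-5,7-bis(methoxymethoxy)-2-[4-(3-methylbut-2-enyloxy)phenyl]chromen-4-one, via aryne 16 (not isolated), via ortho-acyl phenoxide 17 (not isolated)
Conditions: CsF (4 equiv), 7 (1.5 equiv), THF, 125 °C, sealed tube
Reagents that add atoms: none
Why: Fluoride attacks silicon in 7 and triflate leaves to give aryne 16; the caesium carboxylate of 15 adds through oxygen to the aryne carbon remote from the flanking MOM ether, the aryl anion so formed attacks the neighbouring ester carbonyl, and the four-membered alkoxide opens to the ortho-acyl phenoxide 17 (net insertion of the aryne into the acyl C–O bond, an anionic Fries-type acyl shift). The closest known reaction type is the fluoride-mediated insertion of arynes into the C–O bond of carboxylic acids, which with unsaturated acids continues by oxa-Michael closure to chromanones and flavones. Ring C closes by 6-endo-trig addition of the phenoxide to C2 followed by loss of methoxide (addition–elimination), which also erases the alkene geometry. No stereocentre is formed. The step needs regioselective addition to the unsymmetrical aryne, which the C5 alkoxy group should secure by stabilising the aryl anion at C4a inductively and by distorting the aryne towards attack at C8a. It also needs acyl transfer to outrun protonation of the aryl anion, which the high temperature and the absence of any other proton source should favour.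

Step 10
Reactants: 18 3-methoxy-5,7-bis(methoxymethoxy)-2-[4-(3-methylbut-2-enyloxy)phenyl]chromen-4-one
Product: 20 5,7-dihydroxy-3-methoxy-2-[4-(3-methylbut-2-enyloxy)phenyl]chromen-4-one, via bis(trimethylsilyl) ether 19 (not isolated)
Conditions: TMSOTf, 2,2′-bipyridyl, MeCN, 0 °C → rt; then H2O
Reagents that add atoms: none
Why: Cleavage of aromatic MOM acetals by a bipyridyl-buffered silyl triflate, which should convert each aryl MOM ether into the aryl silyl ether (19) and an N-methoxymethylbipyridinium salt before water hydrolyses the silyl ethers; no free protic acid is present, so the prenyl ether and the C3 methoxy group should survive.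

Compound list
1 | phloroglucinol (benzene-1,3,5-triol) | Oc1cc(O)cc(O)c1 | starting material
2 | 3,5-bis(methoxymethoxy)phenol | COCOc1cc(O)cc(OCOC)c1 | intermediate
3 | 2-bromo-3,5-bis(methoxymethoxy)phenol | COCOc1cc(O)c(Br)c(OCOC)c1 | intermediate
4 | [2-bromo-3,5-bis(methoxymethoxy)phenoxy]trimethylsilane | COCOc1cc(O[Si](C)(C)C)c(Br)c(OCOC)c1 | intermediate
5 | [2,4-bis(methoxymethoxy)-6-(trimethylsilyloxy)phenyl]lithium | [Li]c1c(O[Si](C)(C)C)cc(OCOC)cc1OCOC | intermediate (not isolated)
6 | lithium 3,5-bis(methoxymethoxy)-2-(trimethylsilyl)phenoxide | [Li+].[O-]c1cc(OCOC)cc(OCOC)c1[Si](C)(C)C | intermediate (not isolated)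
7 | 3,5-bis(methoxymethoxy)-2-(trimethylsilyl)phenyl trifluoromethanesulfonate | COCOc1cc(OCOC)c([Si](C)(C)C)c(OS(=O)(=O)C(F)(F)F)c1 | intermediate
8 | methyl 4-hydroxybenzoate | COC(=O)c1ccc(O)cc1 | starting material
9 | prenyl bromide (1-bromo-3-methylbut-2-ene) | CC(C)=CCBr | starting material
10 | methyl 4-(3-methylbut-2-enyloxy)benzoate | COC(=O)c1ccc(OCC=C(C)C)cc1 | intermediate
11 | methyl methoxyacetate | COCC(=O)OC | starting material
12 | lithium enolate of methyl methoxyacetate (chelated geometry, O–Li cis to the 2-methoxy group) | [Li+].[O-]/C(OC)=C\OC | intermediate (not isolated)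
13 | methyl 2-methoxy-3-oxo-3-[4-(3-methylbut-2-enyloxy)phenyl]propanoate (racemic) | COC(C(=O)OC)C(=O)c1ccc(OCC=C(C)C)cc1 | intermediate
14 | methyl (Z)-2,3-dimethoxy-3-[4-(3-methylbut-2-enyloxy)phenyl]prop-2-enoate | COC(=O)/C(OC)=C(/OC)c1ccc(OCC=C(C)C)cc1 | intermediate
15 | (Z)-2,3-dimethoxy-3-[4-(3-methylbut-2-enyloxy)phenyl]prop-2-enoic acid | OC(=O)/C(OC)=C(/OC)c1ccc(OCC=C(C)C)cc1 | intermediate
16 | 3,5-bis(methoxymethoxy)benzyne | COCOC1=CC#CC(OCOC)=C1 | intermediate (not isolated)
17 | (Z)-1-[2-hydroxy-4,6-bis(methoxymethoxy)phenyl]-2,3-dimethoxy-3-[4-(3-methylbut-2-enyloxy)phenyl]prop-2-en-1-one, present in the flask as its phenoxide | COCOc1cc(O)c(C(=O)/C(OC)=C(/OC)c2ccc(OCC=C(C)C)cc2)c(OCOC)c1 | intermediate (not isolated)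
18 | 3-methoxy-5,7-bis(methoxymethoxy)-2-[4-(3-methylbut-2-enyloxy)phenyl]chromen-4-one | COCOc1cc(OCOC)c2c(c1)oc(-c1ccc(OCC=C(C)C)cc1)c(OC)c2=O | intermediate
19 | 3-methoxy-2-[4-(3-methylbut-2-enyloxy)phenyl]-5,7-bis(trimethylsilyloxy)chromen-4-one | COc1c(-c2ccc(OCC=C(C)C)cc2)oc2cc(O[Si](C)(C)C)cc(O[Si](C)(C)C)c2c1=O | intermediate (not isolated)
20 | 5,7-dihydroxy-3-methoxy-2-[4-(3-methylbut-2-enyloxy)phenyl]chromen-4-one (5,7-dihydroxy-3-methoxy-4'-prenyloxyflavone) | COc1c(-c2ccc(OCC=C(C)C)cc2)oc2cc(O)cc(O)c2c1=O | target

Total step count: 10. Longest linear sequence: 6 steps (steps 1–4, 9, 10; the acid branch, steps 5–8, 9, 10, is equally long).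

Steps most likely to fail

Step 9. Protonation of the aryl anion before the acyl shift (simple O-arylation of the acid), ene capture of the aryne by the prenyl double bond, or addition with the wrong orientation would divert the key step. The fallback builds the same three bonds stepwise and sets out from bromophenol 3 and acid 15. Esterification (EDC·HCl, DMAP, CH2Cl2) should give 2-bromo-3,5-bis(methoxymethoxy)phenyl (Z)-2,3-dimethoxy-3-[4-(3-methylbut-2-enyloxy)phenyl]prop-2-enoate F1. Bromine–lithium exchange (n-BuLi, THF, −100 °C) should then trigger the 1,3 shift of the acyl group from oxygen to carbon (anionic Fries rearrangement started by halogen–metal exchange) and give the lithium phenoxide of 17. On warming, or with K2CO3 in MeOH, this should close ring C with loss of methoxide, and the fallback comes back to the route at 18. The position of the bromine fixes the regiochemistry.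

Step 7. C-Methylation of the ambident enolate may compete with the wanted O-methylation. The fallback sets out from 13 and installs the enol ether by ketalisation and elimination instead of alkylation. Ketalisation (HC(OMe)3, cat. camphorsulfonic acid, MeOH, 40 °C) should give methyl 2,3,3-trimethoxy-3-[4-(3-methylbut-2-enyloxy)phenyl]propanoate F2 (racemic). E1cB loss of methanol from its ester enolate (LiN(SiMe3)2, THF, −78 °C → 0 °C) should then return to the route at 14.

Step 2. Bromination between the two MOM ethers, or a second bromination, would erode the supply of the aryne precursor. The fallback sets out from 2 and introduces silicon by directed ortho-metalation instead of bromination and silyl shift. Carbamoylation (ClCONEt2, K2CO3, MeCN) should give 3,5-bis(methoxymethoxy)phenyl N,N-diethylcarbamate F3. Lithiation at the position flanked by the carbamate and one MOM ether and silylation (s-BuLi, TMEDA, THF, −78 °C; then Me3SiCl) should give 3,5-bis(methoxymethoxy)-2-(trimethylsilyl)phenyl N,N-diethylcarbamate F4. Reductive removal of the carbamate (LiAlH4, THF, 0 °C → rt) should give 3,5-bis(methoxymethoxy)-2-(trimethylsilyl)phenol F5, and triflation (NaH, PhNTf2, THF) returns to the route at 7.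

Further compounds
F1 | step 9 | 2-bromo-3,5-bis(methoxymethoxy)phenyl (Z)-2,3-dimethoxy-3-[4-(3-methylbut-2-enyloxy)phenyl]prop-2-enoate | COCOc1cc(OC(=O)/C(OC)=C(/OC)c2ccc(OCC=C(C)C)cc2)c(Br)c(OCOC)c1
F2 | step 7 | methyl 2,3,3-trimethoxy-3-[4-(3-methylbut-2-enyloxy)phenyl]propanoate (racemic) | COC(=O)C(OC)C(OC)(OC)c1ccc(OCC=C(C)C)cc1
F3 | step 2 | 3,5-bis(methoxymethoxy)phenyl N,N-diethylcarbamate | CCN(CC)C(=O)Oc1cc(OCOC)cc(OCOC)c1
F4 | step 2 | 3,5-bis(methoxymethoxy)-2-(trimethylsilyl)phenyl N,N-diethylcarbamate | CCN(CC)C(=O)Oc1cc(OCOC)cc(OCOC)c1[Si](C)(C)C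
F5 | step 2 | 3,5-bis(methoxymethoxy)-2-(trimethylsilyl)phenol | COCOc1cc(O)c([Si](C)(C)C)c(OCOC)c1
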